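Between −12 °C and 37 °C the earlier runs differ in two readings: how long the solid substrate lasts and how much target stands at the finish.

common to all: solid substrate 0.89 M
- eta: first nucleophile 0.50 equiv; second nucleophile 0.98 equiv; temperature −12 °C; run made earlier
- gamma: first nucleophile 0.50 equiv; second nucleophile 1.5 equiv; temperature 37 °C; run made earlier
- cedar: first nucleophile 0.500 equiv; second nucleophile 0.700 equiv; temperature 55 °C; time 3.0 h
- birch: first nucleophile 0.500 equiv; second nucleophile 0.700 equiv; temperature 25 °C; time 3.0 h
- maple: first nucleophile 0.500 equiv; second nucleophile 0.700 equiv; temperature −35 °C; time 3.0 h
- ash: first nucleophile 0.500 equiv; second nucleophile 0.700 equiv; temperature −5 °C; time 3.0 h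

| run | time / h | target / % | solid substrate / % |
|---|---|---|---|
| eta | 6.00 | 5 | 53 |
| eta | 15.0 | 14 | 42 |
| eta | 30.0 | 29 | 27 |
| eta | 60.0 | 47 | 2 |
| eta | 120 | 50 | 3 |
| gamma | 0.833 | 44 | 0 |
| gamma | 2.00 | 46 | 2 |
| gamma | 4.00 | 44 | 0 |
| gamma | 6.00 | 48 | 1 |
| gamma | 10.0 | 44 | 0 |

(readings scatter by 1.5 percentage points)

- the best flask by amount of target, in percent of the solid substrate charged; "all alike" if 1.5 percentage points covers them all (cedar / birch / maple / ash / all alike)
- amount of target at the end, in percent of the solid substrate charged, cedar
- amount of target at the end, in percent of the solid substrate charged, birch
- amount of target at the end, in percent of the solid substrate charged, maple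
- amount of target at the end, in percent of the solid substrate charged, ash

- as a solid, counted per litre of solution: solid substrate
- steps thought possible: starting material -> intermediate; first nucleophile + intermediate -> target; second nucleophile + intermediate -> other capture product; intermediate -> solvolysis product; solid substrate <-> starting material
- at the start none of the solid substrate is in solution
- what has only dissolved of solid substrate counts as not reacted

Take the main route first: starting material gives intermediate, and first nucleophile captures it. First nucleophile is then the limiting reagent, and target is capped at 0.500 of the solid substrate charged. The eta run reaches 50% at its last reading.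

Next comes the supply. In the eta run, target climbs from 5% at 6.00 h to 29% at 30.0 h, a pace of 0.0100 h⁻¹ of the charge, while solid substrate still stands. At that pace 3.0 h gives 3.00%. Ash, warmer than the eta run, should give somewhat more, and maple, colder, far less. The gamma run reads 0% solid substrate by 0.833 h, so cedar and birch are taken to finish.

Last come the losses, reckoned as a correction to the cap. Define the loss concentration K, the [first nucleophile] at which intermediate goes equally to target and to everything else. The share captured is [first nucleophile]/([first nucleophile] + K). For a constant K, once all the material has reacted, dissolved starting material included, and some first nucleophile is still there, integration gives: solid substrate charged − target = K ln(initial [first nucleophile]/final [first nucleophile]). The gamma run, taken as finished, averages 45.2%, which is 4.8 percentage points under the cap, so 0.208 M. Cedar has the same charges of solid substrate and first nucleophile, so this K returns 45.2% there. Heat may raise K and less second nucleophile may lower it, and these runs cannot separate the two, so this reckoning commits to about that figure for cedar, with birch between it and the cap.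

The forecast gives birch 49%, cedar 48%, ash 6% and maple 0.2%, holding that “that competitor is nearly used up late on”. Its cedar stands higher than this reckoning's.

Birch gives most, 49.4%, against cedar 35.8%, ash 8.64% and maple 0.0553%.

    starting material → intermediate (k = 0.00120 s⁻¹, Ea = 90.0 kJ mol⁻¹)
    first nucleophile + intermediate → target (k = 6.60 L mol⁻¹ s⁻¹, Ea = 36.0 kJ mol⁻¹)
    second nucleophile + intermediate → other capture product (k = 0.160 L mol⁻¹ s⁻¹, Ea = 38.0 kJ mol⁻¹)
    intermediate → solvolysis product (k = 0.590 s⁻¹, Ea = 79.0 kJ mol⁻¹)
    solid substrate ⇌ starting material, rate k5*(cs5 - [starting material]) while solid is left; crystals form when [starting material] > cs5 (solubility = 0.370 M, k = 0.0150 s⁻¹)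
    (constants at 25 °C)

Cedar's solid substrate stood at 0% by 1.50 h, and target then held at 35.8%, with 28% of first nucleophile's charge unused and solvolysis product at 61.9%. Ash at 3.00 h still held 49.3% solid substrate and 41.5% starting material. Cedar's figures give K = 0.453 M, twice the gamma value, and birch, with 1.3% of first nucleophile's charge left, gives 0.104 M, half of it.

The earlier runs and the new flask are simulated from invented constants; scatter was added.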